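**Retrosynthetic overview**

- Ring names: ring A is the benzene ring of the chromene (C4a, C5 to C8, C8a), ring B the pyran (O1, C2 to C4), ring C the gem-dimethyl β-triketone (filicinic acid) ring. The last disconnection is the CH2 bridge between C6 of ring A and the free ring CH of ring C (phenolic Mannich base plus isobutyrylfilicinic acid).
- Ring B is disconnected at O1–C8a and C4–C4a. 2-Methylbut-3-yn-2-ol supplies O1, C2 with both methyl groups, C3 and C4. It is joined with a 2,6-difluoroaryl isopropyl ketone and 2-(trimethylsilyl)ethanol in a three-component one-pot SNAr / SNAr / propargyl Claisen / oxa-6π sequence.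
- Enabling feature: in ring A the C8 isobutyryl carbonyl is ortho to both C8a and C7, so both oxygen-bearing carbons next to it are SNAr-activated positions of an aryl ketone. C4a is the only hydrogen-bearing carbon ortho to C8a, so the sigmatropic shift can deliver C4 only there.
- Order of ring formation: ring A is bought (3,5-difluorophenol), ring B closes in step 3, ring C arises by dearomatizing gem-dimethylation of an acylphloroglucinol (steps 6 and 7), and the halves are joined in step 8.

Key step: step 3

Remark (assumption): the β-triketone ring is written throughout as the enol tautomer of the target SMILES; its tautomers interconvert freely. The target has no stereocenter.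

**Route**

Step 1
Reactants: 1 3,5-difluorophenol; 2 2-(trimethylsilyl)ethanol
Product: 3 (2-(3,5-difluorophenoxy)ethyl)trimethylsilane
Conditions: PPh3, diisopropyl azodicarboxylate (DIAD), THF, 0 °C to rt
Reagents that add atoms: none
Why: Mitsunobu etherification of the acidic phenol with a primary alcohol should be clean, and it installs the future C5 oxygen in a form that tolerates organolithium and alkoxide chemistry and is later removed by fluoride.

Step 2
Reactants: 3 (2-(3,5-difluorophenoxy)ethyl)trimethylsilane
Product: 5 1-(2,6-difluoro-4-(2-(trimethylsilyl)ethoxy)phenyl)-2-methylpropan-1-one, via aryllithium 4 (not isolated)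
Conditions: n-BuLi, THF, −78 °C; then N-methoxy-N-methylisobutyramide, −78 to −20 °C; aq. NH4Cl
Reagents that add atoms: N-methoxy-N-methylisobutyramide, CC(C)C(=O)N(C)OC
Why: Directed ortho-lithiation should occur at the C–H flanked by both fluorines (the most acidic position), and acylation of the aryllithium by the N-methoxy-N-methylamide stops at the ketone stage.

Step 3
Reactants: 5 1-(2,6-difluoro-4-(2-(trimethylsilyl)ethoxy)phenyl)-2-methylpropan-1-one; 6 2-methylbut-3-yn-2-ol; 2 2-(trimethylsilyl)ethanol
Product: 11 1-(2,2-dimethyl-5,7-bis(2-(trimethylsilyl)ethoxy)-2H-chromen-8-yl)-2-methylpropan-1-one, via fluoro propargyl ether 7 (not isolated), via aryl propargyl ether 8 (not isolated), via ortho-allenylphenol 9 (not isolated), via ortho-quinone methide 10 (not isolated)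
Conditions: 6, NaH, THF/DMAc, 0 to 25 °C; then 2, NaH, 60 °C; then AcOH (0.2 equiv), 150 °C
Reagents that add atoms: none
Why: The sodium alkoxide of 6 should displace one of the two equivalent ortho fluorides of 5 by addition–elimination (SNAr, the anionic adduct being stabilized by the ortho isobutyryl carbonyl) to form O1–C8a in 7, and the alkoxide of 2 then displaces the second fluoride to place the C7 oxygen in 8; on heating, 8 undergoes a [3,3] propargyl Claisen shift onto C4a (forming C4–C4a), enolization to 9, a 1,5-hydrogen shift to 10 and oxa-6π electrocyclization. The closest known reactions are SNAr of ortho-fluoroaryl ketones with alkoxides (including alkoxides of tertiary propargylic alcohols on activated fluoroarenes) and the thermal rearrangement of aryl 1,1-dimethylpropargyl ethers to 2,2-dimethyl-2H-chromenes. Ring B is closed by thermal disrotatory oxa-6π electrocyclization of the (Z)-dienone 10, which re-forms the O1–C2 bond that the sigmatropic shift had opened; no stereocenter is created. The step needs mono-substitution by the tertiary alkoxide, which the bulk of the nucleophile and the lower reactivity of the ring after the first substitution should secure, and it needs the Claisen shift to end at C4a, which is secured because the other ortho carbon (C8) carries the acyl group and has no hydrogen for rearomatization. The quaternary propargylic carbon excludes base-induced propargyl–allenyl isomerization and benzofuran formation and accelerates the rearrangement.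

Step 4
Reactants: 11 1-(2,2-dimethyl-5,7-bis(2-(trimethylsilyl)ethoxy)-2H-chromen-8-yl)-2-methylpropan-1-one
Product: 12 1-(5,7-dihydroxy-2,2-dimethyl-2H-chromen-8-yl)-2-methylpropan-1-one
Conditions: CsF, DMF, 90 °C; aq. NH4Cl
Reagents that add atoms: none
Why: Fluoride attack at silicon should trigger β-elimination (loss of ethene) of both 2-(trimethylsilyl)ethyl aryl ethers, helped by the acyl-stabilized phenoxide leaving groups, under non-acidic and non-reducing conditions that leave the C3=C4 bond and the ketone untouched.

Step 5
Reactants: 12 1-(5,7-dihydroxy-2,2-dimethyl-2H-chromen-8-yl)-2-methylpropan-1-one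
Product: 13 1-(6-((dimethylamino)methyl)-5,7-dihydroxy-2,2-dimethyl-2H-chromen-8-yl)-2-methylpropan-1-one
Conditions: N,N-dimethylmethyleneiminium iodide, K2CO3, MeCN, 0 °C to rt
Reagents that add atoms: N,N-dimethylmethyleneiminium iodide, C=[N+](C)C.[I-]
Why: Mannich aminomethylation should occur at C6, the only free position of ring A and the most nucleophilic carbon because it lies between two hydroxyl groups.

Step 6
Reactants: 14 phloroglucinol (benzene-1,3,5-triol)
Product: 15 2-methyl-1-(2,4,6-trihydroxyphenyl)propan-1-one (phlorisobutyrophenone)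
Conditions: isobutyryl chloride, AlCl3, PhNO2/CH2Cl2, 0 to 45 °C; aq. HCl
Reagents that add atoms: isobutyryl chloride, CC(C)C(Cl)=O
Why: Friedel–Crafts C-acylation of the highly nucleophilic phloroglucinol; one equivalent of acyl chloride and the deactivating effect of the first acyl group should limit diacylation.

Step 7
Reactants: 15 2-methyl-1-(2,4,6-trihydroxyphenyl)propan-1-one
Product: 17 3,5-dihydroxy-6,6-dimethyl-2-(2-methylpropanoyl)cyclohexa-2,4-dien-1-one (isobutyrylfilicinic acid), via C-monomethyl ketone 16 (not isolated)
Conditions: NaOMe, MeI, MeOH, 0 °C to rt; aq. HCl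
Reagents that add atoms: iodomethane, CI
Why: Base-mediated C-methylation of the acylphloroglucinol polyanion, in which the second alkylation at the same ring carbon dearomatizes the ring to the gem-dimethyl β-triketone (the classical entry to acylfilicinic acids).

Step 8
Reactants: 13 1-(6-((dimethylamino)methyl)-5,7-dihydroxy-2,2-dimethyl-2H-chromen-8-yl)-2-methylpropan-1-one; 17 isobutyrylfilicinic acid
Product: 19 Uliginosin B, via ring A ortho-quinone methide 18 (not isolated)
Conditions: 1,4-dioxane, 90 °C; dilute aq. HCl wash
Reagents that add atoms: none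
Why: The acidic β-triketone 17 should protonate the benzylic amine, thermal loss of dimethylamine gives 18, and Michael addition of the triketone enolate through its ring CH forms the methylene bridge and restores ring A (phenolic Mannich base alkylation of a 1,3-dicarbonyl compound).

**Compound list**

1 | 3,5-difluorophenol | Oc1cc(F)cc(F)c1 | starting material
2 | 2-(trimethylsilyl)ethanol | C[Si](C)(C)CCO | starting material
3 | (2-(3,5-difluorophenoxy)ethyl)trimethylsilane | C[Si](C)(C)CCOc1cc(F)cc(F)c1 | intermediate
4 | (2,6-difluoro-4-(2-(trimethylsilyl)ethoxy)phenyl)lithium | [Li]c1c(F)cc(OCC[Si](C)(C)C)cc1F | intermediate (not isolated)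
5 | 1-(2,6-difluoro-4-(2-(trimethylsilyl)ethoxy)phenyl)-2-methylpropan-1-one | CC(C)C(=O)c1c(F)cc(OCC[Si](C)(C)C)cc1F | intermediate
6 | 2-methylbut-3-yn-2-ol | CC(C)(O)C#C | starting material
7 | 1-(2-fluoro-6-((2-methylbut-3-yn-2-yl)oxy)-4-(2-(trimethylsilyl)ethoxy)phenyl)-2-methylpropan-1-one | CC(C)C(=O)c1c(F)cc(OCC[Si](C)(C)C)cc1OC(C)(C)C#C | intermediate (not isolated)
8 | 2-methyl-1-(2-((2-methylbut-3-yn-2-yl)oxy)-4,6-bis(2-(trimethylsilyl)ethoxy)phenyl)propan-1-one | CC(C)C(=O)c1c(OCC[Si](C)(C)C)cc(OCC[Si](C)(C)C)cc1OC(C)(C)C#C | intermediate (not isolated)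
9 | 1-(2-hydroxy-3-(3-methylbuta-1,2-dien-1-yl)-4,6-bis(2-(trimethylsilyl)ethoxy)phenyl)-2-methylpropan-1-one | CC(C)C(=O)c1c(OCC[Si](C)(C)C)cc(OCC[Si](C)(C)C)c(C=C=C(C)C)c1O | intermediate (not isolated)
10 | (6Z)-6-(3-methylbut-2-en-1-ylidene)-2-(2-methylpropanoyl)-3,5-bis(2-(trimethylsilyl)ethoxy)cyclohexa-2,4-dien-1-one | CC(C)=C/C=C1\C(=O)C(C(=O)C(C)C)=C(OCC[Si](C)(C)C)C=C1OCC[Si](C)(C)C | intermediate (not isolated)
11 | 1-(2,2-dimethyl-5,7-bis(2-(trimethylsilyl)ethoxy)-2H-chromen-8-yl)-2-methylpropan-1-one | CC(C)C(=O)c1c(OCC[Si](C)(C)C)cc(OCC[Si](C)(C)C)c2C=CC(C)(C)Oc12 | intermediate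
12 | 1-(5,7-dihydroxy-2,2-dimethyl-2H-chromen-8-yl)-2-methylpropan-1-one | CC(C)C(=O)c1c(O)cc(O)c2C=CC(C)(C)Oc12 | intermediate
13 | 1-(6-((dimethylamino)methyl)-5,7-dihydroxy-2,2-dimethyl-2H-chromen-8-yl)-2-methylpropan-1-one | CC(C)C(=O)c1c(O)c(CN(C)C)c(O)c2C=CC(C)(C)Oc12 | intermediate
14 | phloroglucinol (benzene-1,3,5-triol) | Oc1cc(O)cc(O)c1 | starting material
15 | 2-methyl-1-(2,4,6-trihydroxyphenyl)propan-1-one (phlorisobutyrophenone) | CC(C)C(=O)c1c(O)cc(O)cc1O | intermediate
16 | 2-methyl-1-(2,4,6-trihydroxy-3-methylphenyl)propan-1-one | CC(C)C(=O)c1c(O)cc(O)c(C)c1O | intermediate (not isolated)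
17 | 3,5-dihydroxy-6,6-dimethyl-2-(2-methylpropanoyl)cyclohexa-2,4-dien-1-one (isobutyrylfilicinic acid) | CC(C)C(=O)C1=C(O)C=C(O)C(C)(C)C1=O | intermediate
18 | 7-hydroxy-2,2-dimethyl-6-methylidene-8-(2-methylpropanoyl)-2H-chromen-5(6H)-one | CC(C)C(=O)C1=C(O)C(=C)C(=O)C2=C1OC(C)(C)C=C2 | intermediate (not isolated)
19 | Uliginosin B | CC(C)C(=O)C1=C(O)C(Cc2c(O)c3c(c(C(=O)C(C)C)c2O)OC(C)(C)C=C3)=C(O)C(C)(C)C1=O | target

**Step count and risks**

Total step count: 8. Longest linear sequence: 6 (steps 1, 2, 3, 4, 5 and 8); steps 6 and 7 form the second branch.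

Most likely to fail, first: step 3. The first SNAr stage may stop short or go on to double displacement, ketone enolization may stall the second displacement, and the silylethyl groups may be lost thermally before the rearrangement is complete. The fallback abandons the fluoride logic and sets out from 15. Knoevenagel condensation of 15 with 3-methylbut-2-enal (ethylenediammonium diacetate, toluene or xylene, reflux) is followed in the same flask by oxa-6π electrocyclization of the resulting dienone onto the hydroxyl ortho to the acyl group. This should give 12 directly, where the fallback rejoins the route; the 6-acyl regioisomer that can form beside it would be removed by chromatography. This fallback makes no compound outside the list (F0).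

Second: step 8. Amine elimination may be slow and force temperatures at which retro-Michael exchange of the methylene bridge scrambles the two halves into the symmetrical dimers. The fallback sets out from 13, which is N-methylated (MeI, acetone, rt) to 1-(5,7-dihydroxy-2,2-dimethyl-8-(2-methylpropanoyl)-2H-chromen-6-yl)-N,N,N-trimethylmethanaminium iodide F1. With the sodium enolate of 17 (NaHCO3 or NaH, THF/DMF, 0 °C to rt) F1 should release 18 without heating, and the enolate traps it to give 19, where the fallback ends.

Third: step 7. Under- and over-methylation and O-methylation may give mixtures of mono-, gem-di- and trimethylated products. The fallback sets out from 15, which is acylated a second time (isobutyryl chloride, AlCl3, PhNO2/CH2Cl2) to 1,1'-(2,4,6-trihydroxy-1,3-phenylene)bis(2-methylpropan-1-one) F2. Its single free ring carbon can only be gem-dimethylated (MeI, NaOMe, MeOH), which should give 3,5-dihydroxy-6,6-dimethyl-2,4-bis(2-methylpropanoyl)cyclohexa-2,4-dien-1-one F3. Acid-mediated removal of one of its two equivalent acyl groups (aq. H2SO4, about 80 °C, controlled by time) should give 17, where the fallback rejoins the route.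

**Further compounds**

F0 | step 3 | none | none
F1 | step 8 | 1-(5,7-dihydroxy-2,2-dimethyl-8-(2-methylpropanoyl)-2H-chromen-6-yl)-N,N,N-trimethylmethanaminium iodide | CC(C)C(=O)c1c(O)c(C[N+](C)(C)C)c(O)c2C=CC(C)(C)Oc12.[I-]
F2 | step 7 | 1,1'-(2,4,6-trihydroxy-1,3-phenylene)bis(2-methylpropan-1-one) | CC(C)C(=O)c1c(O)cc(O)c(C(=O)C(C)C)c1O
F3 | step 7 | 3,5-dihydroxy-6,6-dimethyl-2,4-bis(2-methylpropanoyl)cyclohexa-2,4-dien-1-one | CC(C)C(=O)C1=C(O)C(C(=O)C(C)C)=C(O)C(C)(C)C1=O
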